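## Retrosynthetic overview

1. The target comes from fluoride desilylation of its 7‑O‑TIPS ether; the 3'‑OH is put in late by IBX ortho‑hydroxylation of the 4'‑phenol.
2. The C5'–CMe2CH=CH2 bond comes from an aromatic Claisen rearrangement of the 4'‑O‑prenyl ether.
3. The C3–C1' bond and the (R)‑C3 centre come from one new step: an enantioselective palladium‑catalysed reductive Heck hydroarylation of a 7‑silyloxy‑2H‑chromene with a ring B aryl bromide.
4. No ring is built. Rings A and C are bought together as 7‑hydroxychroman‑4‑one and adjusted to the 2H‑chromene first; ring B is bought as 4‑bromo‑3‑methoxyphenol and joined second.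

Assumption: the sense of induction in step 5 cannot be known in advance; the route is written with (R)‑DTBM‑SEGPHOS, and the (S)‑ligand is used instead if it proves to be the one that gives the (R) product.

## Route

Step 1
Reactants: 1 7‑hydroxychroman‑4‑one
Product: 2 7‑(triisopropylsilyloxy)chroman‑4‑one
Conditions: TIPSCl, imidazole, DMF, rt
Reagents that add atoms: chlorotriisopropylsilane (TIPSCl), CC(C)[Si](Cl)(C(C)C)C(C)C
Why: Imidazole‑promoted silyl ether formation on the phenol; TIPS is chosen because it survives borohydride, catalytic acid, hydrogenolysis, carbonate base, 190 °C and IBX, and leaves last with fluoride.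

Step 2
Reactants: 2 7‑(triisopropylsilyloxy)chroman‑4‑one
Product: 3 rac‑7‑(triisopropylsilyloxy)chroman‑4‑ol
Conditions: NaBH4, MeOH/THF, 0 °C
Reagents that add atoms: none
Why: Borohydride reduction of the aryl ketone; the new carbinol centre is racemic and is removed in the next step.

Step 3
Reactants: 3 rac‑7‑(triisopropylsilyloxy)chroman‑4‑ol
Product: 4 7‑(triisopropylsilyloxy)‑2H‑chromene
Conditions: p‑TsOH·H2O (5 mol %), toluene, 80 °C, 4 Å MS
Reagents that add atoms: none
Why: Acid‑catalysed E1 dehydration, in which the C4 benzylic cation is stabilised by the ring oxygen and the para silyloxy group and loses H from C3 to give the conjugated chromene.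

Step 4
Reactants: 5 4‑bromo‑3‑methoxyphenol
Product: 6 4‑(benzyloxy)‑1‑bromo‑2‑methoxybenzene
Conditions: BnBr, K2CO3, acetone, reflux
Reagents that add atoms: benzyl bromide, BrCc1ccccc1
Why: Williamson ether synthesis; benzyl masks the phenol during the palladium step and is later removed orthogonally to TIPS.

Step 5
Reactants: 4 7‑(triisopropylsilyloxy)‑2H‑chromene; 6 4‑(benzyloxy)‑1‑bromo‑2‑methoxybenzene
Product: 7 (R)‑3‑[4‑(benzyloxy)‑2‑methoxyphenyl]‑7‑(triisopropylsilyloxy)chroman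
Conditions: Pd2(dba)3 (2.5 mol %), (R)‑DTBM‑SEGPHOS (6 mol %), HCO2Na (2 equiv), 2‑MeTHF/MeOH (4:1), 70 °C; chromene 1.5 equiv
Reagents that add atoms: none
Why: Proposed new method: an enantioselective intermolecular reductive Heck (formal hydroarylation) of a 2H‑chromene, in which oxidative addition of 6 to zerovalent palladium and bromide dissociation in the protic medium give a cationic arylpalladium bisphosphine complex that inserts the C3=C4 bond syn, with aryl going to C3 and palladium to the benzylic C4 (η3‑benzyl), the chiral ligand selecting the alkene face and so setting C3 as R, after which the only β‑hydrogen (on C3) is anti to palladium so β‑hydride elimination is blocked and formate decarboxylation followed by C–H reductive elimination releases the isoflavan; the closest known reaction types are the racemic Heck oxyarylation and hydroarylation of 2H‑chromenes (same regiochemistry) and enantioselective reductive Heck reactions of norbornenes and tethered alkenes.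

Step 6
Reactants: 7 (R)‑3‑[4‑(benzyloxy)‑2‑methoxyphenyl]‑7‑(triisopropylsilyloxy)chroman
Product: 8 (R)‑3‑(4‑hydroxy‑2‑methoxyphenyl)‑7‑(triisopropylsilyloxy)chroman
Conditions: H2 (1 atm), 10% Pd/C, EtOAc/EtOH, rt
Reagents that add atoms: none
Why: Catalytic hydrogenolysis of the benzyl aryl ether at a stage with no alkene present; the TIPS ether and the C3 centre (no heteroatom on it) are untouched.

Step 7
Reactants: 8 (R)‑3‑(4‑hydroxy‑2‑methoxyphenyl)‑7‑(triisopropylsilyloxy)chroman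
Product: 9 (R)‑3‑[2‑methoxy‑4‑(3‑methylbut‑2‑enyloxy)phenyl]‑7‑(triisopropylsilyloxy)chroman
Conditions: prenyl bromide, K2CO3, acetone, 50 °C
Reagents that add atoms: prenyl bromide (1‑bromo‑3‑methylbut‑2‑ene), CC(C)=CCBr
Why: Williamson O‑alkylation (SN2 at the primary allylic bromide) of the only free phenol.

Step 8
Reactants: 9 (R)‑3‑[2‑methoxy‑4‑(3‑methylbut‑2‑enyloxy)phenyl]‑7‑(triisopropylsilyloxy)chroman
Product: 11 (R)‑3‑[4‑hydroxy‑2‑methoxy‑5‑(2‑methylbut‑3‑en‑2‑yl)phenyl]‑7‑(triisopropylsilyloxy)chroman, via ortho‑dienone 10 (not isolated)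
Conditions: PhNEt2, 190 °C, sealed tube
Reagents that add atoms: none
Why: Aromatic Claisen [3,3]‑sigmatropic rearrangement with allyl inversion puts the 1,1‑dimethylallyl group on the less hindered ortho carbon C5' (C3' is squeezed between the oxygen and the buttressed OMe, and the para carbon is blocked), and the dienone then tautomerises to the phenol.

Step 9
Reactants: 11 (R)‑3‑[4‑hydroxy‑2‑methoxy‑5‑(2‑methylbut‑3‑en‑2‑yl)phenyl]‑7‑(triisopropylsilyloxy)chroman
Product: 13 (R)‑3‑[3,4‑dihydroxy‑2‑methoxy‑5‑(2‑methylbut‑3‑en‑2‑yl)phenyl]‑7‑(triisopropylsilyloxy)chroman, via ortho‑quinone 12 (not isolated)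
Conditions: IBX (1.1 equiv), DMF, 0 °C to rt; then aq Na2S2O4
Reagents that add atoms: 2‑iodoxybenzoic acid (IBX), O=C1OI(=O)(O)c2ccccc12
Why: IBX ortho‑oxygenation of a phenol, in which the phenol binds pentavalent iodine and oxygen is delivered to the only free ortho carbon (C3') to give the ortho‑quinone, which dithionite reduces in the same pot to the catechol; the silyl ether keeps the ring A oxygen out of the oxidation.

Step 10
Reactants: 13 (R)‑3‑[3,4‑dihydroxy‑2‑methoxy‑5‑(2‑methylbut‑3‑en‑2‑yl)phenyl]‑7‑(triisopropylsilyloxy)chroman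
Product: 14 (R)‑3‑[3,4‑dihydroxy‑2‑methoxy‑5‑(2‑methylbut‑3‑en‑2‑yl)phenyl]chroman‑7‑ol (CNP0167796.1)
Conditions: TBAF (1.1 equiv), AcOH (1.5 equiv), THF, 0 °C, under argon
Reagents that add atoms: none
Why: Fluoride‑mediated cleavage of the aryl silyl ether, buffered with acetic acid so the catechol is not exposed to base and air; the alkene, the ethers and C3 are inert.

## Compound list

1 | 7‑hydroxychroman‑4‑one | O=C1CCOc2cc(O)ccc12 | starting material
2 | 7‑(triisopropylsilyloxy)chroman‑4‑one | O=C1CCOc2cc(O[Si](C(C)C)(C(C)C)C(C)C)ccc12 | intermediate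
3 | rac‑7‑(triisopropylsilyloxy)chroman‑4‑ol | OC1CCOc2cc(O[Si](C(C)C)(C(C)C)C(C)C)ccc12 | intermediate
4 | 7‑(triisopropylsilyloxy)‑2H‑chromene | C1=Cc2ccc(O[Si](C(C)C)(C(C)C)C(C)C)cc2OC1 | intermediate
5 | 4‑bromo‑3‑methoxyphenol | COc1cc(O)ccc1Br | starting material
6 | 4‑(benzyloxy)‑1‑bromo‑2‑methoxybenzene | COc1cc(OCc2ccccc2)ccc1Br | intermediate
7 | (R)‑3‑[4‑(benzyloxy)‑2‑methoxyphenyl]‑7‑(triisopropylsilyloxy)chroman | COc1cc(OCc2ccccc2)ccc1[C@@H]1COc2cc(O[Si](C(C)C)(C(C)C)C(C)C)ccc2C1 | intermediate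
8 | (R)‑3‑(4‑hydroxy‑2‑methoxyphenyl)‑7‑(triisopropylsilyloxy)chroman | COc1cc(O)ccc1[C@@H]1COc2cc(O[Si](C(C)C)(C(C)C)C(C)C)ccc2C1 | intermediate
9 | (R)‑3‑[2‑methoxy‑4‑(3‑methylbut‑2‑enyloxy)phenyl]‑7‑(triisopropylsilyloxy)chroman | COc1cc(OCC=C(C)C)ccc1[C@@H]1COc2cc(O[Si](C(C)C)(C(C)C)C(C)C)ccc2C1 | intermediate
10 | ortho‑dienone: 3‑methoxy‑6‑(2‑methylbut‑3‑en‑2‑yl)‑4‑[(3R)‑7‑(triisopropylsilyloxy)chroman‑3‑yl]cyclohexa‑2,4‑dien‑1‑one (C6 unassigned) | C=CC(C)(C)C1C=C([C@@H]2COc3cc(O[Si](C(C)C)(C(C)C)C(C)C)ccc3C2)C(OC)=CC1=O | intermediate (not isolated)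
11 | (R)‑3‑[4‑hydroxy‑2‑methoxy‑5‑(2‑methylbut‑3‑en‑2‑yl)phenyl]‑7‑(triisopropylsilyloxy)chroman | C=CC(C)(C)c1cc([C@@H]2COc3cc(O[Si](C(C)C)(C(C)C)C(C)C)ccc3C2)c(OC)cc1O | intermediate
12 | ortho‑quinone: 3‑methoxy‑6‑(2‑methylbut‑3‑en‑2‑yl)‑4‑[(3R)‑7‑(triisopropylsilyloxy)chroman‑3‑yl]cyclohexa‑3,5‑diene‑1,2‑dione | C=CC(C)(C)C1=CC([C@@H]2COc3cc(O[Si](C(C)C)(C(C)C)C(C)C)ccc3C2)=C(OC)C(=O)C1=O | intermediate (not isolated)
13 | (R)‑3‑[3,4‑dihydroxy‑2‑methoxy‑5‑(2‑methylbut‑3‑en‑2‑yl)phenyl]‑7‑(triisopropylsilyloxy)chroman | C=CC(C)(C)c1cc([C@@H]2COc3cc(O[Si](C(C)C)(C(C)C)C(C)C)ccc3C2)c(OC)c(O)c1O | intermediate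
14 | (R)‑3‑[3,4‑dihydroxy‑2‑methoxy‑5‑(2‑methylbut‑3‑en‑2‑yl)phenyl]chroman‑7‑ol | C=CC(C)(C)c1cc([C@@H]2COc3cc(O)ccc3C2)c(OC)c(O)c1O | target

## Step count and risks

Total steps: 10. Longest linear sequence: 9 steps (1 → 14 through steps 1, 2, 3, 5, 6, 7, 8, 9, 10); the ring B branch is 7 steps from 5.

The three steps most likely to fail:

Step 5 (the proposed new reaction). The risks are hydrodebromination of 6 before insertion, low enantioselectivity, and slow oxidative addition of the electron‑rich bromide. The fallback uses known chemistry, sets out from ketone 2 and bromide 6 and comes back to the route at 8. Palladium‑catalysed ketone α‑arylation (Pd2(dba)3, XPhos, NaOtBu, THF, 60 °C) joins 2 and 6 to give the racemic isoflavanone 3‑[4‑(benzyloxy)‑2‑methoxyphenyl]‑7‑(triisopropylsilyloxy)chroman‑4‑one F1. Asymmetric transfer hydrogenation with dynamic kinetic resolution (RuCl[(R,R)‑TsDPEN](p‑cymene), HCO2H/Et3N, EtOAc, 40 °C) then gives the cis alcohol (3R,4R)‑3‑[4‑(benzyloxy)‑2‑methoxyphenyl]‑7‑(triisopropylsilyloxy)chroman‑4‑ol F2; C3 epimerises through the enol while the divalent ruthenium hydride reduces only the matched enantiomer. Hydrogenolysis (H2, Pd/C, EtOH/AcOH) removes the benzylic hydroxyl and the benzyl ether together and delivers 8.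

Step 8 (Claisen rearrangement). The risks are loss of the prenyl group, migration to C3', and the abnormal Claisen product on prolonged heating. The fallback replaces the sigmatropic step by a cross‑coupling, sets out from phenol 8 and comes back at 11. Ortho‑selective bromination (NBS, cat. iPr2NH, CH2Cl2, −78 °C) at the carbon ortho to OH and para to OMe gives (R)‑3‑(5‑bromo‑4‑hydroxy‑2‑methoxyphenyl)‑7‑(triisopropylsilyloxy)chroman F3. A branched‑selective Suzuki–Miyaura coupling with 3‑methylbut‑2‑enylboronic acid pinacol ester (Pd(OAc)2, a bulky biaryl dialkylphosphine chosen for γ‑selectivity, K3PO4, THF/H2O, 40 °C) then joins the allyl unit through its γ‑carbon and gives 11.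

Step 9 (IBX hydroxylation). The risks are slow oxygen transfer to the flanked C3' position and tautomerisation of ortho‑quinone 12 to a para‑quinone methide, which would erase C3. The fallback avoids any quinone, sets out from phenol 11 and comes back at 13. Magnesium‑mediated ortho‑formylation (MgCl2, Et3N, paraformaldehyde, MeCN, reflux) at the only free ortho carbon gives 2‑hydroxy‑6‑methoxy‑3‑(2‑methylbut‑3‑en‑2‑yl)‑5‑[(3R)‑7‑(triisopropylsilyloxy)chroman‑3‑yl]benzaldehyde F4. Dakin oxidation (aq H2O2, NaOH, THF/H2O, 0 °C) proceeds through the aryl formate 2‑hydroxy‑6‑methoxy‑3‑(2‑methylbut‑3‑en‑2‑yl)‑5‑[(3R)‑7‑(triisopropylsilyloxy)chroman‑3‑yl]phenyl formate F5, which is hydrolysed in the same flask to catechol 13.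

## Further compounds

F1 | step 5 | 3‑[4‑(benzyloxy)‑2‑methoxyphenyl]‑7‑(triisopropylsilyloxy)chroman‑4‑one (racemic) | COc1cc(OCc2ccccc2)ccc1C1COc2cc(O[Si](C(C)C)(C(C)C)C(C)C)ccc2C1=O
F2 | step 5 | (3R,4R)‑3‑[4‑(benzyloxy)‑2‑methoxyphenyl]‑7‑(triisopropylsilyloxy)chroman‑4‑ol | COc1cc(OCc2ccccc2)ccc1[C@@H]1COc2cc(O[Si](C(C)C)(C(C)C)C(C)C)ccc2[C@@H]1O
F3 | step 8 | (R)‑3‑(5‑bromo‑4‑hydroxy‑2‑methoxyphenyl)‑7‑(triisopropylsilyloxy)chroman | COc1cc(O)c(Br)cc1[C@@H]1COc2cc(O[Si](C(C)C)(C(C)C)C(C)C)ccc2C1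
F4 | step 9 | 2‑hydroxy‑6‑methoxy‑3‑(2‑methylbut‑3‑en‑2‑yl)‑5‑[(3R)‑7‑(triisopropylsilyloxy)chroman‑3‑yl]benzaldehyde | C=CC(C)(C)c1cc([C@@H]2COc3cc(O[Si](C(C)C)(C(C)C)C(C)C)ccc3C2)c(OC)c(C=O)c1O
F5 | step 9 | 2‑hydroxy‑6‑methoxy‑3‑(2‑methylbut‑3‑en‑2‑yl)‑5‑[(3R)‑7‑(triisopropylsilyloxy)chroman‑3‑yl]phenyl formate (not isolated) | C=CC(C)(C)c1cc([C@@H]2COc3cc(O[Si](C(C)C)(C(C)C)C(C)C)ccc3C2)c(OC)c(OC=O)c1O
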